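## Retrosynthetic overview
1. Avoided: biomimetic Ag2O oxidative coupling (racemic, regio-mixtures), and Sharpless AD or epoxide routes that close the ring by Mitsunobu/SN2 at a C(sp3)–O bond.
2. The target comes from one global DIBAL-H reduction of a trans-benzodioxane carrying a C2 ethyl ester, an ethyl acrylate and an aryl pivalate. This reveals both CH2OH groups and the phenol together.
3. The 1,4-dioxane is the only ring formed. It is closed last, at the aryl C(sp2)–O bond, by Pd etherification of ArBr with the benzylic OH, so no bond to a stereocentre is touched.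
4. Key step: both stereocentres are set at once by Ru-catalysed asymmetric transfer hydrogenation with dynamic kinetic resolution (ATH-DKR) of a racemic α-aryloxy-β-keto ester.
5. The keto ester comes from SN2 union of ethyl 5-bromoferulate (from 5-bromovanillin) with an α-bromo-β-keto ester (from syringic acid).

Assumption: the SMILES was read as the trans-(2S,3S) isomer (C2 bears the aryl group, C3 bears CH2OH, E-alkene). Reagents that donate atoms are numbered as starting materials. Catalysts, bases and solvents are not numbered.

## Route

**Step 1**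
Reactants: 1 syringic acid (4-hydroxy-3,5-dimethoxybenzoic acid); 2 pivaloyl chloride
Product: 3 3,5-dimethoxy-4-(pivaloyloxy)benzoic acid
Conditions: PivCl (2.3 equiv), pyridine, DMAP (cat.), CH2Cl2, 0 °C→rt; then NaHCO3, THF/H2O, rt; acidify to pH 2
Reagents that add atoms: pivaloyl chloride, CC(C)(C)C(=O)Cl
Why: DMAP-catalysed O-acylation; the transient mixed anhydride is hydrolysed by bicarbonate, while the aryl pivalate flanked by two OMe groups survives and later suppresses quinone-methide ionisation at the benzylic carbon.

**Step 2**
Reactants: 3; 4 potassium ethyl malonate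
Product: 5 ethyl 3-[3,5-dimethoxy-4-(pivaloyloxy)phenyl]-3-oxopropanoate
Conditions: CDI, THF, rt; then 4, MgCl2, Et3N, MeCN, rt→45 °C; aq. citric acid
Reagents that add atoms: potassium ethyl malonate, CCOC(=O)CC(=O)[O-].[K+] (loses CO2)
Why: Masamune–Brooks decarboxylative Claisen of the acyl imidazolide with the magnesium malonate enolate, which is near-neutral so the aryl pivalate is untouched.

**Step 3**
Reactants: 5; 6 N-bromosuccinimide
Product: 7 (±)-ethyl 2-bromo-3-[3,5-dimethoxy-4-(pivaloyloxy)phenyl]-3-oxopropanoate
Conditions: NBS (1.02 equiv), NH4OAc (10 mol %), Et2O, 0 °C→rt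
Reagents that add atoms: NBS, O=C1CCC(=O)N1Br
Why: Electrophilic α-bromination of the β-keto ester enol, which is much faster than bromination of an arene deactivated by the acyl and OPiv groups; one equivalent limits dibromination.

**Step 4**
Reactants: 8 5-bromovanillin (3-bromo-4-hydroxy-5-methoxybenzaldehyde); 9 ethyl hydrogen malonate
Product: 10 ethyl (E)-3-(3-bromo-4-hydroxy-5-methoxyphenyl)prop-2-enoate (ethyl 5-bromoferulate)
Conditions: 9 (1.5 equiv), pyridine, piperidine (cat.), 80 °C
Reagents that add atoms: ethyl hydrogen malonate, CCOC(=O)CC(=O)O (loses CO2 and H2O)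
Why: Knoevenagel–Doebner condensation tolerates the free acidic phenol, and decarboxylative elimination gives the E-cinnamate, fixing the alkene geometry and removing the aldehyde before the hydride steps.

**Step 5**
Reactants: 7; 10
Product: 11 (±)-ethyl 2-{2-bromo-4-[(E)-3-ethoxy-3-oxoprop-1-enyl]-6-methoxyphenoxy}-3-[3,5-dimethoxy-4-(pivaloyloxy)phenyl]-3-oxopropanoate
Conditions: K2CO3 (1.3 equiv), acetone, 0 °C→rt; mild acid work-up
Reagents that add atoms: none (both partners are the reactants above; HBr is lost)
Why: Williamson-type SN2 of the phenoxide on the doubly activated secondary bromide forms the Cβ–O bond with the correct regiochemistry (O para to the side chain); Br+ transfer to the phenoxide ring is blocked because both ortho positions and the para position are substituted.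

**Step 6 (key step)**
Reactants: 11
Product: 12 ethyl (2R,3S)-2-{2-bromo-4-[(E)-3-ethoxy-3-oxoprop-1-enyl]-6-methoxyphenoxy}-3-[3,5-dimethoxy-4-(pivaloyloxy)phenyl]-3-hydroxypropanoate (syn)
Conditions: RuCl[(R,R)-TsDPEN](p-cymene) (2 mol %), HCO2H/Et3N 5:2, CH2Cl2, 30 °C
Reagents that add atoms: none (H only)
Why: In this Noyori–Ikariya ATH with DKR, Et3N racemises C2 through the enol faster than reduction, the (R,R)-catalyst delivers hydride in the same spatial sense that gives (R)-1-phenylethanol (here labelled 3S because CH(OAr)CO2Et outranks aryl), and the Felkin–Anh-matched C2 enantiomer (C–OAr anti to hydride) reacts faster to give the syn-(2R,3S) product; the reaction is established for α-alkoxy- and α-amido-β-keto esters, the α-aryloxy case is a substrate extension, and the cinnamate, ArBr and esters are inert.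

**Step 7**
Reactants: 12
Product: 13 ethyl (2R,3S)-3-[3,5-dimethoxy-4-(pivaloyloxy)phenyl]-6-[(E)-3-ethoxy-3-oxoprop-1-enyl]-8-methoxy-2,3-dihydro-1,4-benzodioxine-2-carboxylate (trans)
Conditions: Pd(OAc)2 (3 mol %), 2-(di-tert-butylphosphino)-1,1'-binaphthyl (4 mol %), K3PO4 (1.5 equiv), toluene, 70 °C
Reagents that add atoms: none (HBr is lost)
Why: In this Buchwald-type intramolecular Pd-catalysed aryl etherification, oxidative addition to Ar–Br, deprotonation of the Pd-bound benzylic OH and C(sp2)–O reductive elimination break no bond at either stereocentre, so syn-12 maps with retention onto trans-13; the bulky ligand outcompetes β-hydride elimination, and the insoluble mild base limits retro-aldol and ester enolisation.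

**Step 8**
Reactants: 13
Product: 14 target, 4-[(2S,3S)-3-(hydroxymethyl)-7-[(E)-3-hydroxyprop-1-enyl]-5-methoxy-2,3-dihydro-1,4-benzodioxin-2-yl]-2,6-dimethoxyphenol
Conditions: DIBAL-H (9 equiv), CH2Cl2, −78→−20 °C; aq. Rochelle salt
Reagents that add atoms: none (H only)
Why: Global DIBAL-H reduction takes the C2 ester to CH2OH, reduces the cinnamate 1,2 to the E-allylic alcohol and cleaves the pivalate to the phenol in one operation; low temperature prevents epimerisation and reductive ring opening, and the C–CH2OH descriptor changes from R to S only because CIP priorities change.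

## Compound list
1 | syringic acid | COc1cc(C(=O)O)cc(OC)c1O | starting material
2 | pivaloyl chloride | CC(C)(C)C(=O)Cl | starting material
3 | 3,5-dimethoxy-4-(pivaloyloxy)benzoic acid | COc1cc(C(=O)O)cc(OC)c1OC(=O)C(C)(C)C | intermediate
4 | potassium ethyl malonate | CCOC(=O)CC(=O)[O-].[K+] | starting material
5 | ethyl 3-[3,5-dimethoxy-4-(pivaloyloxy)phenyl]-3-oxopropanoate | CCOC(=O)CC(=O)c1cc(OC)c(OC(=O)C(C)(C)C)c(OC)c1 | intermediate
6 | N-bromosuccinimide | O=C1CCC(=O)N1Br | starting material
7 | (±)-ethyl 2-bromo-3-[3,5-dimethoxy-4-(pivaloyloxy)phenyl]-3-oxopropanoate | CCOC(=O)C(Br)C(=O)c1cc(OC)c(OC(=O)C(C)(C)C)c(OC)c1 | intermediate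
8 | 5-bromovanillin | COc1cc(C=O)cc(Br)c1O | starting material
9 | ethyl hydrogen malonate | CCOC(=O)CC(=O)O | starting material
10 | ethyl (E)-5-bromoferulate | CCOC(=O)/C=C/c1cc(Br)c(O)c(OC)c1 | intermediate
11 | (±)-α-aryloxy-β-keto ester | CCOC(=O)/C=C/c1cc(Br)c(OC(C(=O)OCC)C(=O)c2cc(OC)c(OC(=O)C(C)(C)C)c(OC)c2)c(OC)c1 | intermediate
12 | syn-(2R,3S)-β-hydroxy-α-aryloxy ester | COc1cc([C@H](O)[C@@H](Oc2c(Br)cc(/C=C/C(=O)OCC)cc2OC)C(=O)OCC)cc(OC)c1OC(=O)C(C)(C)C | intermediate
13 | trans-(2R,3S)-benzodioxane diester pivalate | COc1cc([C@@H]2Oc3cc(/C=C/C(=O)OCC)cc(OC)c3O[C@H]2C(=O)OCC)cc(OC)c1OC(=O)C(C)(C)C | intermediate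
14 | target (CID11188887), trans-(2S,3S) | COc1cc([C@@H]2Oc3cc(/C=C/CO)cc(OC)c3O[C@H]2CO)cc(OC)c1O | target

## Totals and risks
Total steps: 8. Longest linear sequence: 7 (steps 1, 2, 3, 5, 6, 7, 8).

The three steps most likely to fail:

1. **Step 6.**
   - Risk: the bulky di-ortho-substituted aryloxy group may slow reduction or erode the syn:anti ratio or ee.
   - Fallback: replace catalysis with an auxiliary. Run an Evans boron syn-glycolate aldol of the N-(aryloxyacetyl) imide of (R)-4-benzyl-2-oxazolidinone (aryloxy unit from 10) with 4-O-pivaloylsyringaldehyde. Exchanging the auxiliary for OEt then gives the same 12.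

2. **Step 7.**
   - Risks: retro-aldol of the β-hydroxy ester, β-hydride elimination back to 11, or racemisation of 13 by base-induced E1cB ring opening and oxa-Michael re-closure.
   - Fallback: change the bond that closes the ring. Build the DKR substrate from ethyl 5-hydroxyferulate, made from 3,4-dihydroxy-5-methoxybenzaldehyde, where the more acidic 4-OH alkylates first. Run the same DKR, unmask the syringyl phenol, and close Cα–O by acid-promoted p-quinone-methide cyclisation. The Cβ centre set in the DKR then dictates the trans product under thermodynamic control.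

3. **Step 5.**
   - Risk: the hindered phenoxide may react slowly with the secondary bromide, or debrominate 7 by halophilic attack.
   - Fallback: switch from SN2 to carbenoid chemistry. Carry out diazo transfer on 5 (p-ABSA, Et3N), then Rh2(OAc)4-catalysed O–H insertion of the α-diazo-β-keto ester into phenol 10. This gives 11 under neutral conditions.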